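The cyclopentane (ring C13–C17) is cut at C14–C15. The target carries a cis-epoxide on these two adjacent ring carbons, on the face opposite the C13 side chain; read as a cis-1,2-diol, this is the signature of a reductive carbonyl–carbonyl coupling. In one operation SmI2 joins the two aldehyde carbons of an acyclic (2R,3R)-2,3-disubstituted pentanedial, closing the five-membered ring, forming C14–C15 and setting both carbinol centres. The precursor carries C12 as a benzyloxymethyl group on C13 and the C18 carbinol as a silyl ether on the C17 branch; chlorine (with inversion), the triene ester chain and the epoxide are added afterwards.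

Key step: step 10

Remark on the chemistry: target atoms are numbered C1 (ester carbon) to C20 and this numbering is kept for all intermediates; the configuration in the target SMILES is read as 13S, 14R, 15S, 17R, 18S. The C12 oxygen is carried as a benzyl ether, brought in with benzyl chloromethyl ether and removed by hydrogenolysis before any alkene is present.

**Route**

Step 1
Reactants: 1 methyl (2R)-2-hydroxybutanoate
Product: 2 methyl (2R)-2-[(tert-butyldimethylsilyl)oxy]butanoate
Conditions: TBSCl, imidazole, DMF, 0 °C → rt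
Reagents that add atoms: tert-butyldimethylsilyl chloride, CC(C)(C)[Si](C)(C)Cl
Why: Imidazole-promoted silylation of a secondary α-hydroxy ester is routine and does not touch the stereocentre, so C18 stays R.

Step 2
Reactants: 2 methyl (2R)-2-[(tert-butyldimethylsilyl)oxy]butanoate
Product: 3 (2R)-2-[(tert-butyldimethylsilyl)oxy]butanal
Conditions: i-Bu2AlH (1.1 equiv), CH2Cl2, −78 °C; MeOH, aq. KNaC4H4O6
Reagents that add atoms: none
Why: Partial ester reduction with i-Bu2AlH at −78 °C stops at the aluminium hemiacetal, which is reliable for α-silyloxy esters and releases the aldehyde on work-up without epimerising C18.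

Step 3
Reactants: 3 (2R)-2-[(tert-butyldimethylsilyl)oxy]butanal; 4 methyl 2-[bis(2,2,2-trifluoroethoxy)phosphoryl]acetate
Product: 5 methyl (2Z,4R)-4-[(tert-butyldimethylsilyl)oxy]hex-2-enoate
Conditions: KN(SiMe3)2, 18-crown-6, THF, −78 °C
Reagents that add atoms: none
Why: Still–Gennari olefination: the electron-poor phosphonate under dissociating conditions eliminates rapidly from the kinetically formed adduct and should give the (Z)-enoate, while −78 °C keeps the α-silyloxy aldehyde configurationally intact.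

Step 4
Reactants: 5 methyl (2Z,4R)-4-[(tert-butyldimethylsilyl)oxy]hex-2-enoate
Product: 6 (2Z,4R)-4-[(tert-butyldimethylsilyl)oxy]hex-2-en-1-ol
Conditions: i-Bu2AlH (2.2 equiv), CH2Cl2, −78 °C
Reagents that add atoms: none
Why: 1,2-Reduction of an enoate by i-Bu2AlH should give the allylic alcohol with the Z geometry retained.

Step 5
Reactants: 6 (2Z,4R)-4-[(tert-butyldimethylsilyl)oxy]hex-2-en-1-ol; 7 triethyl orthoacetate
Product: 9 ethyl (3S,4R)-4-[(tert-butyldimethylsilyl)oxy]-3-ethenylhexanoate, via ketene acetal 8 (not isolated)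
Conditions: neat 7 (excess), EtCO2H (cat.), 140 °C, EtOH distilled off
Reagents that add atoms: none
Why: Johnson–Claisen rearrangement: the ketene acetal 8 undergoes the [3,3] shift that forms C13–C17, and in the Z olefin allylic 1,3-strain holds C18–H in the alkene plane so that the ketene acetal carbon is expected to add to C17 anti to the C18–O bond (Felkin–Anh-type arrangement), which sets C17 as required (3S in 9).

Step 6
Reactants: 9 ethyl (3S,4R)-4-[(tert-butyldimethylsilyl)oxy]-3-ethenylhexanoate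
Product: 12 (4R)-4-[(1R)-1-[(tert-butyldimethylsilyl)oxy]propyl]oxan-2-one, via alkylborane 10 (not isolated), via hydroxy ester 11 (not isolated)
Conditions: 9-BBN, THF, 0 °C → rt; 30% H2O2, aq. NaOAc, 0 °C → rt; then PPTS (cat.), toluene, 80 °C
Reagents that add atoms: hydrogen peroxide, OO
Why: Anti-Markovnikov hydroboration–oxidation of the terminal vinyl group (9-BBN leaves esters alone) gives the δ-hydroxy ester 11, which should lactonise under mild acid catalysis without affecting any stereocentre.

Step 7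
Reactants: 12 (4R)-4-[(1R)-1-[(tert-butyldimethylsilyl)oxy]propyl]oxan-2-one; 13 benzyl chloromethyl ether
Product: 15 (3R,4R)-3-[(benzyloxy)methyl]-4-[(1R)-1-[(tert-butyldimethylsilyl)oxy]propyl]oxan-2-one, via lithium enolate 14 (not isolated)
Conditions: LiN(i-Pr)2, THF, −78 °C; then 13, −78 → −30 °C
Reagents that add atoms: none
Why: Lactone enolate alkylation: the half-chair enolate 14 is attacked by the reactive chloromethyl ether on the face opposite the bulky C17 branch, which should set C13 trans to that branch (3,4-trans, substrate control).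

Step 8
Reactants: 15 (3R,4R)-3-[(benzyloxy)methyl]-4-[(1R)-1-[(tert-butyldimethylsilyl)oxy]propyl]oxan-2-one
Product: 16 (2S,3R)-2-[(benzyloxy)methyl]-3-[(1R)-1-[(tert-butyldimethylsilyl)oxy]propyl]pentane-1,5-diol
Conditions: LiAlH4, THF, 0 °C
Reagents that add atoms: none
Why: Hydride reduction of the lactone to the 1,5-diol outruns enolisation, so C13 is retained, and silyl and benzyl ethers are inert to LiAlH4 at 0 °C.

Step 9
Reactants: 16 (2S,3R)-2-[(benzyloxy)methyl]-3-[(1R)-1-[(tert-butyldimethylsilyl)oxy]propyl]pentane-1,5-diol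
Product: 17 (2R,3R)-2-[(benzyloxy)methyl]-3-[(1R)-1-[(tert-butyldimethylsilyl)oxy]propyl]pentanedial
Conditions: (COCl)2, DMSO, CH2Cl2, −78 °C; i-Pr2NEt, −78 → −30 °C; used crude at once
Reagents that add atoms: none
Why: Double Swern oxidation activates both primary alcohols as alkoxysulfonium ions before base is added, which avoids the lactol/lactone pathway of a 1,5-diol, and the hindered amine at low temperature should limit epimerisation at C13 and β-elimination of the benzyloxy group.

Step 10
Reactants: 17 (2R,3R)-2-[(benzyloxy)methyl]-3-[(1R)-1-[(tert-butyldimethylsilyl)oxy]propyl]pentanedial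
Product: 18 (1S,2R,3R,4R)-3-[(benzyloxy)methyl]-4-[(1R)-1-[(tert-butyldimethylsilyl)oxy]propyl]cyclopentane-1,2-diol
Conditions: SmI2 (2.5 equiv, 0.1 M in THF), t-BuOH (2 equiv), THF, −78 °C → rt; aq. NH4Cl
Reagents that add atoms: none
Why: Single-electron transfer from divalent samarium gives samarium-bound ketyl radicals, and the C14 ketyl carbon bonds to the C15 carbonyl carbon (ketyl–ketyl coupling, or ketyl addition to the samarium-activated second aldehyde followed by a second electron transfer), so two carbons of the same electrophilic polarity are joined and protonation gives the diol. The closest known reaction type is the SmI2-mediated intramolecular pinacol coupling of 1,5-dialdehydes to cis-cyclopentane-1,2-diols. The ring C13–C14–C15–C16–C17 closes in a 5-exo-trig mode, the attacked C=O keeping its oxygen outside the new ring. The cis relationship of the C14 and C15 hydroxyls is controlled by the oxophilic trivalent samarium, which holds both oxygens in one chelate while the C–C bond forms; the face on which this diolate forms is controlled by the C13 stereocentre, whose benzyloxymethyl group lies pseudo-equatorial and sends the bulky samarium alkoxide on the adjacent C14 to the opposite face. The step needs the cis-diol anti to the C13 substituent (1S,2R in 18); chelation together with the α-substituent at C13 should secure this, while the C17 branch, trans to the C13 group and 1,3 to both new carbinol carbons, is expected to have only a minor influence, and the absence of any α-heteroatom at either aldehyde keeps the reduction chemoselective.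

Step 11
Reactants: 18 (1S,2R,3R,4R)-3-[(benzyloxy)methyl]-4-[(1R)-1-[(tert-butyldimethylsilyl)oxy]propyl]cyclopentane-1,2-diol
Product: 19 (3aR,4R,5R,6aS)-4-[(benzyloxy)methyl]-5-[(1R)-1-[(tert-butyldimethylsilyl)oxy]propyl]-2,2-dimethyltetrahydro-4H-cyclopenta[d][1,3]dioxole
Conditions: Me2C(OMe)2, PPTS (cat.), CH2Cl2, rt
Reagents that add atoms: 2,2-dimethoxypropane, COC(C)(C)OC
Why: Acid-catalysed transketalisation gives the cis-fused isopropylidene acetal, which only a cis-1,2-diol on a cyclopentane can form, and it masks C14/C15 through the following steps.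

Step 12
Reactants: 19 (3aR,4R,5R,6aS)-4-[(benzyloxy)methyl]-5-[(1R)-1-[(tert-butyldimethylsilyl)oxy]propyl]-2,2-dimethyltetrahydro-4H-cyclopenta[d][1,3]dioxole
Product: 20 (1R)-1-[(3aR,4R,5R,6aS)-4-[(benzyloxy)methyl]-2,2-dimethyltetrahydro-4H-cyclopenta[d][1,3]dioxol-5-yl]propan-1-ol
Conditions: n-Bu4NF, THF, rt → 40 °C
Reagents that add atoms: none
Why: Fluoride-induced desilylation (driven by Si–F bond formation) frees the C18 hydroxyl, and benzyl ether and acetonide are inert to fluoride.

Step 13
Reactants: 20 (1R)-1-[(3aR,4R,5R,6aS)-4-[(benzyloxy)methyl]-2,2-dimethyltetrahydro-4H-cyclopenta[d][1,3]dioxol-5-yl]propan-1-ol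
Product: 21 (3aR,4R,5R,6aS)-4-[(benzyloxy)methyl]-5-[(1S)-1-chloropropyl]-2,2-dimethyltetrahydro-4H-cyclopenta[d][1,3]dioxole
Conditions: PPh3, CCl4, 2,6-lutidine, MeCN, 0 → 50 °C
Reagents that add atoms: tetrachloromethane, ClC(Cl)(Cl)Cl
Why: Appel reaction: chloride displaces the alkoxyphosphonium ion in an SN2 step, which should invert C18 from R to S, and the buffered neutral medium preserves the acetonide.

Step 14
Reactants: 21 (3aR,4R,5R,6aS)-4-[(benzyloxy)methyl]-5-[(1S)-1-chloropropyl]-2,2-dimethyltetrahydro-4H-cyclopenta[d][1,3]dioxole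
Product: 22 [(3aR,4R,5R,6aS)-5-[(1S)-1-chloropropyl]-2,2-dimethyltetrahydro-4H-cyclopenta[d][1,3]dioxol-4-yl]methanol
Conditions: H2 (1 atm), Pd/C, EtOAc, rt
Reagents that add atoms: none
Why: Hydrogenolysis of the benzyl ether is run before any alkene exists, and an unactivated secondary alkyl chloride and the acetonide should not be reduced over Pd/C in neutral ethyl acetate.

Step 15
Reactants: 22 [(3aR,4R,5R,6aS)-5-[(1S)-1-chloropropyl]-2,2-dimethyltetrahydro-4H-cyclopenta[d][1,3]dioxol-4-yl]methanol
Product: 23 (3aR,4S,5R,6aS)-5-[(1S)-1-chloropropyl]-2,2-dimethyltetrahydro-4H-cyclopenta[d][1,3]dioxole-4-carbaldehyde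
Conditions: Dess–Martin periodinane, NaHCO3, CH2Cl2, 0 °C → rt
Reagents that add atoms: none
Why: Dess–Martin oxidation under buffered, non-basic conditions should give the aldehyde without epimerising C13, whose formyl group is in any case trans to both ring neighbours.

Step 16
Reactants: 24 but-3-yn-1-ol; 25 formaldehyde (used as paraformaldehyde)
Product: 27 pent-2-yne-1,5-diol, via magnesium acetylide alkoxide 26 (not isolated)
Conditions: EtMgBr (2.2 equiv), THF, 0 → 50 °C; then 25, 60 °C; aq. NH4Cl
Reagents that add atoms: none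
Why: Hydroxymethylation of a magnesium acetylide (two equivalents of Grignard reagent because the hydroxyl is deprotonated first) with formaldehyde gives the propargylic alcohol.

Step 17
Reactants: 27 pent-2-yne-1,5-diol
Product: 28 1,5-dibromopent-2-yne
Conditions: CBr4, PPh3, CH2Cl2, 0 °C
Reagents that add atoms: tetrabromomethane, BrC(Br)(Br)Br
Why: Appel bromination converts both primary alcohols into bromides under neutral conditions.

Step 18
Reactants: 28 1,5-dibromopent-2-yne; 29 methyl hex-5-ynoate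
Product: 30 methyl 11-bromoundeca-5,8-diynoate
Conditions: CuI (10 mol%), K2CO3, n-Bu4NBr, DMF, rt
Reagents that add atoms: none
Why: Copper-mediated coupling of a terminal alkyne with a propargylic halide (SN2 displacement by the copper acetylide) gives the skipped diyne, while the homopropargylic primary bromide does not react with the acetylide and the ester tolerates the weak base.

Step 19
Reactants: 30 methyl 11-bromoundeca-5,8-diynoate
Product: 31 methyl (5Z,8Z)-11-bromoundeca-5,8-dienoate
Conditions: H2 (1 atm), Pd/CaCO3 poisoned with Pb(OAc)2 (Lindlar catalyst), quinoline, EtOAc, rt, stopped after 2 equiv H2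
Reagents that add atoms: none
Why: Lindlar semihydrogenation adds H2 syn to each alkyne on the poisoned catalyst and should give the (Z,Z)-skipped diene with the alkyl bromide and ester untouched.

Step 20
Reactants: 31 methyl (5Z,8Z)-11-bromoundeca-5,8-dienoate
Product: 32 [(3Z,6Z)-11-methoxy-11-oxoundeca-3,6-dien-1-yl]triphenylphosphonium bromide
Conditions: PPh3, MeCN, 80 °C
Reagents that add atoms: triphenylphosphine, c1ccc(cc1)P(c1ccccc1)c1ccccc1
Why: SN2 quaternisation of triphenylphosphine by the primary bromide gives the phosphonium salt.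

Step 21
Reactants: 23 (3aR,4S,5R,6aS)-5-[(1S)-1-chloropropyl]-2,2-dimethyltetrahydro-4H-cyclopenta[d][1,3]dioxole-4-carbaldehyde; 32 [(3Z,6Z)-11-methoxy-11-oxoundeca-3,6-dien-1-yl]triphenylphosphonium bromide
Product: 34 methyl (5Z,8Z,11Z)-12-[(3aR,4S,5R,6aS)-5-[(1S)-1-chloropropyl]-2,2-dimethyltetrahydro-4H-cyclopenta[d][1,3]dioxol-4-yl]dodeca-5,8,11-trienoate, via phosphorus ylide 33 (not isolated)
Conditions: NaN(SiMe3)2, THF, −78 °C; then 23, −78 → 0 °C
Reagents that add atoms: none
Why: Wittig olefination of a non-stabilised ylide under lithium-free conditions at low temperature passes through the kinetically favoured cis-oxaphosphetane and should give the (Z)-alkene C11=C12; the phosphonium α-CH is far more acidic than the ester α-CH, so one equivalent of base forms ylide 33 selectively, and the secondary chloride is inert at this temperature.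

Step 22
Reactants: 34 methyl (5Z,8Z,11Z)-12-[(3aR,4S,5R,6aS)-5-[(1S)-1-chloropropyl]-2,2-dimethyltetrahydro-4H-cyclopenta[d][1,3]dioxol-4-yl]dodeca-5,8,11-trienoate
Product: 35 methyl (5Z,8Z,11Z)-12-[(1S,2R,3S,5R)-5-[(1S)-1-chloropropyl]-2,3-dihydroxycyclopentyl]dodeca-5,8,11-trienoate
Conditions: AcOH/H2O (4:1), 50 °C
Reagents that add atoms: none
Why: Acid-catalysed hydrolysis of the isopropylidene acetal frees the cis-diol, and the skipped triene, secondary chloride and methyl ester should tolerate warm aqueous acetic acid.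

Step 23
Reactants: 35 methyl (5Z,8Z,11Z)-12-[(1S,2R,3S,5R)-5-[(1S)-1-chloropropyl]-2,3-dihydroxycyclopentyl]dodeca-5,8,11-trienoate
Product: 38 methyl (5Z,8Z,11Z)-12-[(1R,2S,3R,5S)-3-[(1S)-1-chloropropyl]-6-oxabicyclo[3.1.0]hexan-2-yl]dodeca-5,8,11-trienoate, via cyclic orthoacetate 36 (not isolated), via trans-bromo acetate 37 (not isolated)
Conditions: MeC(OMe)3, PPTS (cat.), CH2Cl2, rt; evaporate; AcBr, CH2Cl2, 0 °C → rt; evaporate; K2CO3, MeOH, rt
Reagents that add atoms: none
Why: One-pot orthoester-based conversion of a cis-diol into an epoxide with overall retention: orthoester exchange gives 36, acetyl bromide turns it via an acetoxonium ion (opened by bromide with inversion) into the trans-bromo acetate 37, and methanolysis of the acetate releases an alkoxide that displaces bromide in a second inversion, so the epoxide should form on the face of the original diol whichever carbinol carbon bromide attacks, while the methyl ester is unchanged in methanol.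

**Compound list**

1 | methyl (2R)-2-hydroxybutanoate | CC[C@@H](O)C(=O)OC | starting material
2 | methyl (2R)-2-[(tert-butyldimethylsilyl)oxy]butanoate | CC[C@@H](O[Si](C)(C)C(C)(C)C)C(=O)OC | intermediate
3 | (2R)-2-[(tert-butyldimethylsilyl)oxy]butanal | CC[C@@H](O[Si](C)(C)C(C)(C)C)C=O | intermediate
4 | methyl 2-[bis(2,2,2-trifluoroethoxy)phosphoryl]acetate | COC(=O)CP(=O)(OCC(F)(F)F)OCC(F)(F)F | starting material
5 | methyl (2Z,4R)-4-[(tert-butyldimethylsilyl)oxy]hex-2-enoate | CC[C@@H](O[Si](C)(C)C(C)(C)C)/C=C\C(=O)OC | intermediate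
6 | (2Z,4R)-4-[(tert-butyldimethylsilyl)oxy]hex-2-en-1-ol | CC[C@@H](O[Si](C)(C)C(C)(C)C)/C=C\CO | intermediate
7 | triethyl orthoacetate (1,1,1-triethoxyethane) | CCOC(C)(OCC)OCC | starting material
8 | mixed ketene acetal, 1-ethoxyethenyl (2Z,4R)-4-[(tert-butyldimethylsilyl)oxy]hex-2-en-1-yl ether | CCOC(=C)OC/C=C\[C@H](O[Si](C)(C)C(C)(C)C)CC | intermediate
9 | ethyl (3S,4R)-4-[(tert-butyldimethylsilyl)oxy]-3-ethenylhexanoate | CCOC(=O)C[C@@H](C=C)[C@H](O[Si](C)(C)C(C)(C)C)CC | intermediate
10 | ethyl (3R,4R)-3-[2-(9-borabicyclo[3.3.1]nonan-9-yl)ethyl]-4-[(tert-butyldimethylsilyl)oxy]hexanoate | CCOC(=O)C[C@@H](CCB1C2CCCC1CCC2)[C@H](O[Si](C)(C)C(C)(C)C)CC | intermediate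
11 | ethyl (3R,4R)-4-[(tert-butyldimethylsilyl)oxy]-3-(2-hydroxyethyl)hexanoate | CCOC(=O)C[C@@H](CCO)[C@H](O[Si](C)(C)C(C)(C)C)CC | intermediate
12 | (4R)-4-[(1R)-1-[(tert-butyldimethylsilyl)oxy]propyl]oxan-2-one | O=C1C[C@@H](CCO1)[C@H](O[Si](C)(C)C(C)(C)C)CC | intermediate
13 | benzyl chloromethyl ether | ClCOCc1ccccc1 | starting material
14 | lithium (4R)-4-[(1R)-1-[(tert-butyldimethylsilyl)oxy]propyl]-5,6-dihydro-4H-pyran-2-olate (enolate of 12) | [Li+].[O-]C1=C[C@@H](CCO1)[C@H](O[Si](C)(C)C(C)(C)C)CC | intermediate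
15 | (3R,4R)-3-[(benzyloxy)methyl]-4-[(1R)-1-[(tert-butyldimethylsilyl)oxy]propyl]oxan-2-one (3,4-trans) | O=C1[C@@H](COCc2ccccc2)[C@@H](CCO1)[C@H](O[Si](C)(C)C(C)(C)C)CC | intermediate
16 | (2S,3R)-2-[(benzyloxy)methyl]-3-[(1R)-1-[(tert-butyldimethylsilyl)oxy]propyl]pentane-1,5-diol | OC[C@@H](COCc1ccccc1)[C@@H](CCO)[C@H](O[Si](C)(C)C(C)(C)C)CC | intermediate
17 | (2R,3R)-2-[(benzyloxy)methyl]-3-[(1R)-1-[(tert-butyldimethylsilyl)oxy]propyl]pentanedial | O=C[C@@H](COCc1ccccc1)[C@@H](CC=O)[C@H](O[Si](C)(C)C(C)(C)C)CC | intermediate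
18 | (1S,2R,3R,4R)-3-[(benzyloxy)methyl]-4-[(1R)-1-[(tert-butyldimethylsilyl)oxy]propyl]cyclopentane-1,2-diol | CC[C@@H](O[Si](C)(C)C(C)(C)C)[C@@H]1C[C@H](O)[C@H](O)[C@H]1COCc1ccccc1 | intermediate
19 | (3aR,4R,5R,6aS)-4-[(benzyloxy)methyl]-5-[(1R)-1-[(tert-butyldimethylsilyl)oxy]propyl]-2,2-dimethyltetrahydro-4H-cyclopenta[d][1,3]dioxole | CC[C@@H](O[Si](C)(C)C(C)(C)C)[C@@H]1C[C@@H]2OC(C)(C)O[C@@H]2[C@H]1COCc1ccccc1 | intermediate
20 | (1R)-1-[(3aR,4R,5R,6aS)-4-[(benzyloxy)methyl]-2,2-dimethyltetrahydro-4H-cyclopenta[d][1,3]dioxol-5-yl]propan-1-ol | CC[C@@H](O)[C@@H]1C[C@@H]2OC(C)(C)O[C@@H]2[C@H]1COCc1ccccc1 | intermediate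
21 | (3aR,4R,5R,6aS)-4-[(benzyloxy)methyl]-5-[(1S)-1-chloropropyl]-2,2-dimethyltetrahydro-4H-cyclopenta[d][1,3]dioxole | CC[C@H](Cl)[C@@H]1C[C@@H]2OC(C)(C)O[C@@H]2[C@H]1COCc1ccccc1 | intermediate
22 | [(3aR,4R,5R,6aS)-5-[(1S)-1-chloropropyl]-2,2-dimethyltetrahydro-4H-cyclopenta[d][1,3]dioxol-4-yl]methanol | CC[C@H](Cl)[C@@H]1C[C@@H]2OC(C)(C)O[C@@H]2[C@H]1CO | intermediate
23 | (3aR,4S,5R,6aS)-5-[(1S)-1-chloropropyl]-2,2-dimethyltetrahydro-4H-cyclopenta[d][1,3]dioxole-4-carbaldehyde | CC[C@H](Cl)[C@@H]1C[C@@H]2OC(C)(C)O[C@@H]2[C@H]1C=O | intermediate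
24 | but-3-yn-1-ol | C#CCCO | starting material
25 | formaldehyde (used as paraformaldehyde) | C=O | starting material
26 | bromomagnesium 4-(bromomagnesio)but-3-yn-1-olate | Br[Mg]OCCC#C[Mg]Br | intermediate
27 | pent-2-yne-1,5-diol | OCC#CCCO | intermediate
28 | 1,5-dibromopent-2-yne | BrCC#CCCBr | intermediate
29 | methyl hex-5-ynoate | C#CCCCC(=O)OC | starting material
30 | methyl 11-bromoundeca-5,8-diynoate | COC(=O)CCCC#CCC#CCCBr | intermediate
31 | methyl (5Z,8Z)-11-bromoundeca-5,8-dienoate | COC(=O)CCC/C=C\C/C=C\CCBr | intermediate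
32 | [(3Z,6Z)-11-methoxy-11-oxoundeca-3,6-dien-1-yl]triphenylphosphonium bromide | [Br-].COC(=O)CCC/C=C\C/C=C\CC[P+](c1ccccc1)(c1ccccc1)c1ccccc1 | intermediate
33 | methyl (5Z,8Z)-11-(triphenyl-λ5-phosphanylidene)undeca-5,8-dienoate (ylide) | COC(=O)CCC/C=C\C/C=C\CC=P(c1ccccc1)(c1ccccc1)c1ccccc1 | intermediate
34 | methyl (5Z,8Z,11Z)-12-[(3aR,4S,5R,6aS)-5-[(1S)-1-chloropropyl]-2,2-dimethyltetrahydro-4H-cyclopenta[d][1,3]dioxol-4-yl]dodeca-5,8,11-trienoate | CC[C@H](Cl)[C@@H]1C[C@@H]2OC(C)(C)O[C@@H]2[C@H]1/C=C\C/C=C\C/C=C\CCCC(=O)OC | intermediate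
35 | methyl (5Z,8Z,11Z)-12-[(1S,2R,3S,5R)-5-[(1S)-1-chloropropyl]-2,3-dihydroxycyclopentyl]dodeca-5,8,11-trienoate | CC[C@H](Cl)[C@@H]1C[C@H](O)[C@H](O)[C@H]1/C=C\C/C=C\C/C=C\CCCC(=O)OC | intermediate
36 | cyclic orthoacetate of 35 (cis-fused 2-methoxy-2-methyl-1,3-dioxolane on C14 and C15, both epimers at the orthoester carbon) | CC[C@H](Cl)[C@@H]1C[C@@H]2OC(C)(OC)O[C@@H]2[C@H]1/C=C\C/C=C\C/C=C\CCCC(=O)OC | intermediate
37 | methyl (5Z,8Z,11Z)-12-[(1S,2R,3R,5R)-2-(acetyloxy)-3-bromo-5-[(1S)-1-chloropropyl]cyclopentyl]dodeca-5,8,11-trienoate | CC[C@H](Cl)[C@@H]1C[C@@H](Br)[C@H](OC(C)=O)[C@H]1/C=C\C/C=C\C/C=C\CCCC(=O)OC | intermediate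
38 | methyl (5Z,8Z,11Z)-12-[(1R,2S,3R,5S)-3-[(1S)-1-chloropropyl]-6-oxabicyclo[3.1.0]hexan-2-yl]dodeca-5,8,11-trienoate (CNP0141251.1) | CC[C@H](Cl)[C@@H]1C[C@@H]2O[C@@H]2[C@H]1/C=C\C/C=C\C/C=C\CCCC(=O)OC | target

**Counts**

Total step count: 23 (18 on the core, 5 on the side-chain phosphonium salt).
Longest linear sequence: 18 steps (steps 1–15, then 21–23).

**Steps most likely to fail**

1. Step 10 (key step). The ring closure may proceed with poor facial control (diol forming on the face of the C13 group), or the β-benzyloxy dialdehyde may epimerise at C13 or undergo simple reduction before the second carbonyl is engaged. The fallback sets out from dialdehyde 17 and returns at diol 18. It replaces reductive coupling by olefin metathesis and osmylation. Double methylenation of 17 with Ph3P=CH2 (THF, −78 → 0 °C) would give tert-butyl{[(3R,4R,5R)-5-[(benzyloxy)methyl]-4-(prop-2-en-1-yl)hept-6-en-3-yl]oxy}dimethylsilane F1. Ring-closing metathesis with the second-generation Grubbs catalyst (H2IMes)(PCy3)Cl2Ru=CHPh in CH2Cl2 at 40 °C would close C14=C15 and give {(1R)-1-[(1R,2R)-2-[(benzyloxy)methyl]cyclopent-3-en-1-yl]propoxy}(tert-butyl)dimethylsilane F2. Dihydroxylation with OsO4 (cat.) and N-methylmorpholine N-oxide in acetone/water is expected on the face opposite the allylic C13 substituent and would give 18.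

2. Step 5. The rearrangement may show poor facial discrimination at C17, or the opposite facial sense, because the controlling C18 centre lies outside the pericyclic array. The fallback sets out from aldehyde 3 and returns at lactone 12. It sets C17 by conjugate addition to an (E)-enoate, for which addition anti to a γ-oxygen substituent is the established sense.
   - Wittig reaction of 3 with Ph3P=CHCO2Me (CH2Cl2, rt) would give methyl (2E,4R)-4-[(tert-butyldimethylsilyl)oxy]hex-2-enoate F3.
   - (CH2=CH)2CuLi with Me3SiCl in THF at −78 °C should add anti to the silyloxy group and give methyl (3R,4R)-4-[(tert-butyldimethylsilyl)oxy]-3-ethenylhexanoate F4. In F4 the ester arm is C16–C15 and the vinyl group is C13–C14, so the two arms must then be brought to the oxidation levels of 12.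
   - i-Bu2AlH would reduce the ester to (3R,4R)-4-[(tert-butyldimethylsilyl)oxy]-3-ethenylhexan-1-ol F5.
   - Ac2O/pyridine would give (3R,4R)-4-[(tert-butyldimethylsilyl)oxy]-3-ethenylhexyl acetate F6.
   - 9-BBN followed by H2O2/NaOAc would give (3S,4R)-4-[(tert-butyldimethylsilyl)oxy]-3-(2-hydroxyethyl)hexyl acetate F7.
   - TEMPO (cat.)/PhI(OAc)2 in aqueous MeCN would give (3R)-5-(acetyloxy)-3-[(1R)-1-[(tert-butyldimethylsilyl)oxy]propyl]pentanoic acid F8.
   - K2CO3/MeOH, acidification and PPTS in warm toluene would remove the acetate and close lactone 12.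

3. Step 13. Displacement at the hindered, β-branched C18 may be slow, so that elimination competes, or an acetonide oxygen on the same ring face may take part and erode the inversion. The fallback sets out from alcohol 20 and returns at chloride 21. It separates activation from displacement. Tf2O/pyridine in CH2Cl2 at −40 °C would give (1R)-1-[(3aR,4R,5R,6aS)-4-[(benzyloxy)methyl]-2,2-dimethyltetrahydro-4H-cyclopenta[d][1,3]dioxol-5-yl]propyl trifluoromethanesulfonate F9. Soluble chloride (n-Bu4NCl, toluene, −40 → 0 °C) should then displace the triflate with inversion at a temperature where elimination and participation are slow, giving 21.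

Further compounds

F1 | step 10 | tert-butyl{[(3R,4R,5R)-5-[(benzyloxy)methyl]-4-(prop-2-en-1-yl)hept-6-en-3-yl]oxy}dimethylsilane | C=C[C@@H](COCc1ccccc1)[C@@H](CC=C)[C@H](O[Si](C)(C)C(C)(C)C)CC
F2 | step 10 | {(1R)-1-[(1R,2R)-2-[(benzyloxy)methyl]cyclopent-3-en-1-yl]propoxy}(tert-butyl)dimethylsilane | CC[C@@H](O[Si](C)(C)C(C)(C)C)[C@@H]1CC=C[C@H]1COCc1ccccc1
F3 | step 5 | methyl (2E,4R)-4-[(tert-butyldimethylsilyl)oxy]hex-2-enoate | CC[C@@H](O[Si](C)(C)C(C)(C)C)/C=C/C(=O)OC
F4 | step 5 | methyl (3R,4R)-4-[(tert-butyldimethylsilyl)oxy]-3-ethenylhexanoate | COC(=O)C[C@H](C=C)[C@H](O[Si](C)(C)C(C)(C)C)CC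
F5 | step 5 | (3R,4R)-4-[(tert-butyldimethylsilyl)oxy]-3-ethenylhexan-1-ol | OCC[C@H](C=C)[C@H](O[Si](C)(C)C(C)(C)C)CC
F6 | step 5 | (3R,4R)-4-[(tert-butyldimethylsilyl)oxy]-3-ethenylhexyl acetate | CC(=O)OCC[C@H](C=C)[C@H](O[Si](C)(C)C(C)(C)C)CC
F7 | step 5 | (3S,4R)-4-[(tert-butyldimethylsilyl)oxy]-3-(2-hydroxyethyl)hexyl acetate | CC(=O)OCC[C@H](CCO)[C@H](O[Si](C)(C)C(C)(C)C)CC
F8 | step 5 | (3R)-5-(acetyloxy)-3-[(1R)-1-[(tert-butyldimethylsilyl)oxy]propyl]pentanoic acid | CC(=O)OCC[C@H](CC(O)=O)[C@H](O[Si](C)(C)C(C)(C)C)CC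
F9 | step 13 | (1R)-1-[(3aR,4R,5R,6aS)-4-[(benzyloxy)methyl]-2,2-dimethyltetrahydro-4H-cyclopenta[d][1,3]dioxol-5-yl]propyl trifluoromethanesulfonate | CC[C@@H](OS(=O)(=O)C(F)(F)F)[C@@H]1C[C@@H]2OC(C)(C)O[C@@H]2[C@H]1COCc1ccccc1
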